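**Plan**

1. Retrosynthetically, the three ester C–O bonds (benzoates on the C2 and C7 oxygens, acetate on the C3 oxygen) are cut first, then C7 goes back to a methyl ester and the C5 carbinol to a ketone masked as a dimethyl ketal; the last cut removes the C3–O and C4–O bonds of the cis-diol.
2. What remains is a chiral cyclohexa-1,4-diene whose ring carbons C1–C6 plus C7, with oxygens on C2, C5 and C7, are those of methyl 5-methoxysalicylate; no ring is ever closed, the benzene ring becomes the carbocycle.
3. The feature that allows the key step: in this diene C3=C4 is an isolated cis-alkene lying between the C2 stereocentre (bulky silyloxy group) and the symmetric C5 ketal, while C1=C6 is deactivated by the C7 ester.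
4. Forward order: dearomatise, reduce C2 enantioselectively, silylate, cis-dihydroxylate C3=C4, unmask and reduce C5, reduce C7, then acylate the oxygens one by one.
5. Stereochemistry: C2 by catalyst control (CBS reduction); C3 and C4 by osmylation anti to the C2 silyloxy group; C5 by hydroxyl-directed hydride delivery from the face of the C3/C4 hydroxyls; the trans C4/C5 diol is then singled out as a butane-2,3-diacetal so that C3 alone takes the acetate.

Key step: step 4

Remark on conventions: in all descriptions the ring is numbered C1 (sp2, carries C7), C2, C3, C4, C5 (the oxygenated sp3 carbons in order) and C6 (vinyl CH). α is the face of the C2 and C5 oxygens of the target, β the face of the C3 and C4 oxygens. In this numbering the target is (2S,3S,4S,5R). The silyl group is taken as TBDPS rather than a smaller silyl group so that it survives the acidic steps 5 and 7.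

**Route**

Step 1
Reactants: 1 methyl 2-hydroxy-5-methoxybenzoate; 2 (diacetoxyiodo)benzene, PhI(OAc)2
Product: 3 methyl 3,3-dimethoxy-6-oxocyclohexa-1,4-diene-1-carboxylate (quinone monoketal: C2 ketone, C5 dimethyl ketal)
Conditions: PhI(OAc)2 (1.1 equiv), MeOH, 0 °C → rt; NaHCO3 work-up
Reagents that add atoms: methanol, CO
Why: Oxidative dearomatisation of a para-methoxyphenol with the trivalent iodine reagent: ligand exchange at iodine and loss of PhI leave a para-oxocarbenium ion that methanol captures at C5, giving the quinone monoketal with no stereocentre.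

Step 2
Reactants: 3 methyl 3,3-dimethoxy-6-oxocyclohexa-1,4-diene-1-carboxylate
Product: 4 methyl (6R)-6-hydroxy-3,3-dimethoxycyclohexa-1,4-diene-1-carboxylate (C2 carbinol, OH on the α face)
Conditions: (S)-2-methyl-CBS-oxazaborolidine (0.2 equiv), BH3·SMe2 (0.7 equiv), THF, −30 °C; MeOH quench, aq. NaHCO3 work-up, no acid
Reagents that add atoms: none
Why: Corey–Bakshi–Shibata reduction, in which the ketone coordinates the oxazaborolidine–borane complex anti to its larger, ester-bearing C1 flank so that hydride is delivered intramolecularly to one face of C2 only, setting the (R)-carbinol by catalyst control while the 1,2-mode of delivery spares the enoate and the ester.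

Step 3
Reactants: 4 methyl (6R)-6-hydroxy-3,3-dimethoxycyclohexa-1,4-diene-1-carboxylate
Product: 5 methyl (6R)-6-[(tert-butyldiphenylsilyl)oxy]-3,3-dimethoxycyclohexa-1,4-diene-1-carboxylate
Conditions: TBDPSCl, imidazole, DMAP (cat.), DMF, rt
Reagents that add atoms: tert-butyl(chloro)diphenylsilane, CC(C)(C)[Si](Cl)(c1ccccc1)c1ccccc1
Why: Imidazole-mediated silylation of a secondary alcohol under basic conditions, which leaves the C2 stereocentre untouched, removes the acid-labile free dienol and installs a bulky, acid-stable group to shield the α face in the next step.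

Step 4
Reactants: 5 methyl (6R)-6-[(tert-butyldiphenylsilyl)oxy]-3,3-dimethoxycyclohexa-1,4-diene-1-carboxylate
Product: 6 methyl (4R,5S,6S)-6-[(tert-butyldiphenylsilyl)oxy]-4,5-dihydroxy-3,3-dimethoxycyclohex-1-ene-1-carboxylate (C2 OTBDPS α; C3 OH and C4 OH β, cis; C5 ketal; C7 ester)
Conditions: OsO4 (5 mol%), N-methylmorpholine N-oxide (1.5 equiv), acetone/H2O (4:1), 0 °C → rt; aq. Na2SO3 quench
Reagents that add atoms: osmium tetroxide, O=[Os](=O)(=O)=O; N-methylmorpholine N-oxide, C[N+]1([O-])CCOCC1; water, O
Why: OsO4 adds suprafacially across C3=C4 in a [3+2] cycloaddition, water hydrolyses the cyclic osmate ester of hexavalent osmium, and N-methylmorpholine N-oxide returns the metal to octavalent OsO4. The closest known reaction type is the catalytic osmylation of cyclic allylic silyl ethers, which follows the empirical rule of attack anti to the allylic oxygen substituent. No ring is closed; only the C3–O and C4–O bonds form. C3 and C4 become stereocentres together, cis to each other because the addition is concerted, and both on the β face because the C2 stereocentre holds the TBDPS-oxy group over the α face while the symmetric C5 ketal adds no bias. The step needs site selectivity for C3=C4 over C1=C6, which is secured because electrophilic OsO4 reacts far more slowly with the trisubstituted, ester-conjugated C1=C6 bond than with the isolated disubstituted one. The neutral medium keeps the ketal and the bis-allylic silyl ether from acid-induced rearomatisation.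

Step 5
Reactants: 6 methyl (4R,5S,6S)-6-[(tert-butyldiphenylsilyl)oxy]-4,5-dihydroxy-3,3-dimethoxycyclohex-1-ene-1-carboxylate
Product: 7 methyl (4R,5S,6S)-6-[(tert-butyldiphenylsilyl)oxy]-4,5-dihydroxy-3-oxocyclohex-1-ene-1-carboxylate (C5 ketone)
Conditions: 1 M aq. HCl, THF, 0 °C → rt
Reagents that add atoms: water, O
Why: Acid-catalysed hydrolysis of the dimethyl ketal to the conjugated C5 ketone, a stable α′,β′-dihydroxy enone of the gabosine type, under dilute acid that the TBDPS ether, the methyl ester and the existing stereocentres tolerate.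

Step 6
Reactants: 7 methyl (4R,5S,6S)-6-[(tert-butyldiphenylsilyl)oxy]-4,5-dihydroxy-3-oxocyclohex-1-ene-1-carboxylate
Product: 8 methyl (3R,4S,5S,6S)-6-[(tert-butyldiphenylsilyl)oxy]-3,4,5-trihydroxycyclohex-1-ene-1-carboxylate (C5 OH α, trans to C4 OH)
Conditions: Me4NBH(OAc)3 (5 equiv), MeCN/AcOH (1:1), −30 → −20 °C
Reagents that add atoms: none
Why: Saksena–Evans hydroxyl-directed reduction: the triacetoxyborohydride exchanges a ligand for the β-face C4 (or C3) hydroxyl and delivers hydride intramolecularly to the β face of the C5 carbonyl, so the new C5 hydroxyl should appear on the α face, trans to C4–OH, while the enoate is not reduced by this weak hydride donor.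

Step 7
Reactants: 8 methyl (3R,4S,5S,6S)-6-[(tert-butyldiphenylsilyl)oxy]-3,4,5-trihydroxycyclohex-1-ene-1-carboxylate
Product: 9 C4,C5-butane-2,3-diacetal of 8 (methyl ester; C2 OTBDPS α; C3 OH β free; C4–O β and C5–O α bridged by a (2S,3S)-2,3-dimethoxybutane-2,3-diyl unit in a trans-fused 1,4-dioxane)
Conditions: 2,2,3,3-tetramethoxybutane, CSA (cat.), MeOH, reflux
Reagents that add atoms: 2,2,3,3-tetramethoxybutane, COC(C)(OC)C(C)(OC)OC
Why: Butane-2,3-diacetal protection under thermodynamic control, which forms the doubly anomerically stabilised trans-fused dioxane only on a trans-diequatorial diol (C4/C5) and not on the cis C3/C4 pair, as known for shikimate-type triols, the two acetal carbons adopting the configuration with both methoxy groups axial.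

Step 8
Reactants: 9 C4,C5-butane-2,3-diacetal methyl ester
Product: 10 C7 allylic alcohol (C1 CH2OH; C2 OTBDPS; C3 OH; C4/C5 butane-2,3-diacetal)
Conditions: iBu2AlH (4 equiv), CH2Cl2, −78 → −20 °C; aq. KNaC4H4O6 work-up
Reagents that add atoms: none
Why: iBu2AlH 1,2-reduction of an α,β-unsaturated methyl ester to the allylic alcohol, with the silyl ether and the diacetal inert to hydride and no stereocentre involved.

Step 9
Reactants: 10 C7 allylic alcohol
Product: 11 C7 benzoate (C1 CH2OBz; C2 OTBDPS; C3 OH; C4/C5 butane-2,3-diacetal)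
Conditions: BzCl (1.05 equiv), pyridine, CH2Cl2, −30 °C
Reagents that add atoms: benzoyl chloride, O=C(Cl)c1ccccc1
Why: Selective acylation of the unhindered primary allylic alcohol at low temperature, the secondary C3 hydroxyl being axial and flanked by the TBDPS ether and the dioxane ring.

Step 10
Reactants: 11 C7 benzoate
Product: 12 C3 acetate (C1 CH2OBz; C2 OTBDPS; C3 OAc; C4/C5 butane-2,3-diacetal)
Conditions: Ac2O, pyridine, DMAP (cat.), CH2Cl2, rt
Reagents that add atoms: acetic anhydride, CC(=O)OC(C)=O
Why: DMAP-catalysed acetylation (nucleophilic catalysis) of the only free hydroxyl left, which places the acetate on C3 with retention since the C–O bond is not broken.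

Step 11
Reactants: 12 C3 acetate
Product: 13 C2 alcohol (C1 CH2OBz; C2 OH α; C3 OAc β; C4/C5 butane-2,3-diacetal)
Conditions: Bu4NF/AcOH (1:1), THF, 0 °C → rt
Reagents that add atoms: none
Why: Fluoride-induced desilylation buffered with acetic acid, in which acetyl transfer is suppressed both by the buffer and by the dioxane-locked half-chair that holds the C2 and C3 oxygens trans-diaxial, and in which any benzoyl shift from the C7 to the C2 oxygen would be corrected by the next step.

Step 12
Reactants: 13 C2 alcohol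
Product: 14 C2,C7-dibenzoate C3-acetate C4,C5-butane-2,3-diacetal
Conditions: BzCl, pyridine, DMAP (cat.), CH2Cl2, 0 °C → rt
Reagents that add atoms: benzoyl chloride, O=C(Cl)c1ccccc1
Why: DMAP-catalysed benzoylation of the allylic C2 alcohol (and of C7–OH should the benzoate have moved), an O-acylation that retains the C2 configuration.

Step 13
Reactants: 14 C2,C7-dibenzoate C3-acetate C4,C5-butane-2,3-diacetal
Product: 15 [(3R,4S,5S,6S)-5-(acetyloxy)-6-(benzoyloxy)-3,4-dihydroxycyclohex-1-en-1-yl]methyl benzoate (target)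
Conditions: TFA/H2O (9:1), 0 °C → rt, short contact; evaporation with toluene
Reagents that add atoms: none
Why: Aqueous trifluoroacetic acid hydrolysis of the butane-2,3-diacetal, the standard removal of this group, to which benzoates and the acetate are stable and which avoids the basic conditions under which the C3 acetate could move to the cis C4 hydroxyl.

**Compound list**

1 | methyl 2-hydroxy-5-methoxybenzoate | COC(=O)c1cc(OC)ccc1O | starting material
2 | (diacetoxyiodo)benzene, PhI(OAc)2 | CC(=O)OI(OC(C)=O)c1ccccc1 | starting material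
3 | methyl 3,3-dimethoxy-6-oxocyclohexa-1,4-diene-1-carboxylate | COC(=O)C1=CC(OC)(OC)C=CC1=O | intermediate
4 | methyl (6R)-6-hydroxy-3,3-dimethoxycyclohexa-1,4-diene-1-carboxylate | COC(=O)C1=CC(OC)(OC)C=C[C@H]1O | intermediate
5 | methyl (6R)-6-[(tert-butyldiphenylsilyl)oxy]-3,3-dimethoxycyclohexa-1,4-diene-1-carboxylate | COC(=O)C1=CC(OC)(OC)C=C[C@H]1O[Si](c1ccccc1)(c1ccccc1)C(C)(C)C | intermediate
6 | methyl (4R,5S,6S)-6-[(tert-butyldiphenylsilyl)oxy]-4,5-dihydroxy-3,3-dimethoxycyclohex-1-ene-1-carboxylate | COC(=O)C1=CC(OC)(OC)[C@H](O)[C@H](O)[C@H]1O[Si](c1ccccc1)(c1ccccc1)C(C)(C)C | intermediate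
7 | methyl (4R,5S,6S)-6-[(tert-butyldiphenylsilyl)oxy]-4,5-dihydroxy-3-oxocyclohex-1-ene-1-carboxylate | COC(=O)C1=CC(=O)[C@H](O)[C@H](O)[C@H]1O[Si](c1ccccc1)(c1ccccc1)C(C)(C)C | intermediate
8 | methyl (3R,4S,5S,6S)-6-[(tert-butyldiphenylsilyl)oxy]-3,4,5-trihydroxycyclohex-1-ene-1-carboxylate | COC(=O)C1=C[C@@H](O)[C@H](O)[C@H](O)[C@H]1O[Si](c1ccccc1)(c1ccccc1)C(C)(C)C | intermediate
9 | C4,C5-butane-2,3-diacetal methyl ester: C2 OTBDPS (α), C3 OH (β), C4–O (β)/C5–O (α) bridged by (2S,3S)-2,3-dimethoxybutane-2,3-diyl; (2S,3S,4R,5R) in route numbering | COC(=O)C1=C[C@H]2O[C@](C)(OC)[C@@](C)(OC)O[C@@H]2[C@H](O)[C@H]1O[Si](c1ccccc1)(c1ccccc1)C(C)(C)C | intermediate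
10 | C7 allylic alcohol: C1 CH2OH, C2 OTBDPS (α), C3 OH (β), C4/C5 butane-2,3-diacetal | OCC1=C[C@H]2O[C@](C)(OC)[C@@](C)(OC)O[C@@H]2[C@H](O)[C@H]1O[Si](c1ccccc1)(c1ccccc1)C(C)(C)C | intermediate
11 | C7 benzoate: C1 CH2OBz, C2 OTBDPS (α), C3 OH (β), C4/C5 butane-2,3-diacetal | O=C(OCC1=C[C@H]2O[C@](C)(OC)[C@@](C)(OC)O[C@@H]2[C@H](O)[C@H]1O[Si](c1ccccc1)(c1ccccc1)C(C)(C)C)c1ccccc1 | intermediate
12 | C3 acetate: C1 CH2OBz, C2 OTBDPS (α), C3 OAc (β), C4/C5 butane-2,3-diacetal | O=C(OCC1=C[C@H]2O[C@](C)(OC)[C@@](C)(OC)O[C@@H]2[C@H](OC(C)=O)[C@H]1O[Si](c1ccccc1)(c1ccccc1)C(C)(C)C)c1ccccc1 | intermediate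
13 | C2 alcohol: C1 CH2OBz, C2 OH (α), C3 OAc (β), C4/C5 butane-2,3-diacetal | O=C(OCC1=C[C@H]2O[C@](C)(OC)[C@@](C)(OC)O[C@@H]2[C@H](OC(C)=O)[C@H]1O)c1ccccc1 | intermediate
14 | C2,C7-dibenzoate C3-acetate: C1 CH2OBz, C2 OBz (α), C3 OAc (β), C4/C5 butane-2,3-diacetal | O=C(OCC1=C[C@H]2O[C@](C)(OC)[C@@](C)(OC)O[C@@H]2[C@H](OC(C)=O)[C@H]1OC(=O)c1ccccc1)c1ccccc1 | intermediate
15 | [(3R,4S,5S,6S)-5-(acetyloxy)-6-(benzoyloxy)-3,4-dihydroxycyclohex-1-en-1-yl]methyl benzoate | CC(=O)O[C@H]1[C@@H](O)[C@H](O)C=C(COC(=O)c2ccccc2)[C@@H]1OC(=O)c1ccccc1 | target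

**Step count and risks**

Total steps: 13. Longest linear sequence: 13 steps (1 to 15); the route is fully linear.

The three steps most likely to fail:

Step 2. The catalyst may discriminate poorly between two sp2 flanks of the ketone, hydride may add in conjugate fashion to the doubly activated C1=C6 bond, and the dienol may rearomatise on work-up. The fallback sets out from 3 and returns at 4. Ketone 3 is reduced without asymmetric induction (NaBH4, CeCl3·7H2O, MeOH, −78 °C; Luche 1,2-reduction) to racemic methyl 6-hydroxy-3,3-dimethoxycyclohexa-1,4-diene-1-carboxylate F1. This is resolved by lipase-catalysed transesterification (Burkholderia cepacia lipase, vinyl acetate, tert-butyl methyl ether, rt). With the ester-bearing flank as the large substituent, the usual enantiopreference of lipases for secondary alcohols should lead to acylation of the (R)-alcohol, giving the (R)-acetate F2 and leaving the (S)-alcohol F3. After separation, F2 is methanolysed (K2CO3, MeOH, 0 °C) to 4.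

Step 6. Non-directed intermolecular hydride delivery could compete with the directed pathway and erode the facial selectivity at C5, the only source of that stereocentre. The fallback sets out from 7 and returns at 8. The cis-diol of 7 is tied up as the C3,C4-acetonide of the enone F4 (2,2-dimethoxypropane, pyridinium p-toluenesulfonate, acetone, rt). Luche reduction (NaBH4, CeCl3·7H2O, MeOH, −78 °C) should then deliver hydride to the α face, away from the dioxolane, to give the C5 β-alcohol acetonide F5. Mitsunobu inversion (4-nitrobenzoic acid, PPh3, diisopropyl azodicarboxylate, THF, 0 °C) gives the C5 α 4-nitrobenzoate acetonide F6. Methanolysis (K2CO3, MeOH, 0 °C) gives the C5 α-alcohol acetonide F7, and aqueous acetic acid (AcOH/H2O 4:1, 40 °C) removes the acetonide to give 8.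

Step 11. Cleavage of the hindered, pseudo-axial silyl ether may be slow under buffered fluoride, and forcing it with unbuffered fluoride could cause loss or transfer of the C3 acetate. The fallback sets out from 11 and returns at 14. The C3 hydroxyl of 11 is etherified instead of acetylated (4-methoxybenzyl 2,2,2-trichloroacetimidate, La(OTf)3 cat., toluene, rt) to the C3 4-methoxybenzyl ether F8. With no acetate present, the silyl ether is cleaved with unbuffered Bu4NF (THF, rt) to the C2 alcohol C3 4-methoxybenzyl ether F9; a benzoyl shift between the C7 and C2 oxygens is inconsequential at this point. Benzoylation (BzCl, pyridine, DMAP, CH2Cl2) gives the C2,C7-dibenzoate C3 4-methoxybenzyl ether F10. Oxidative debenzylation (DDQ, CH2Cl2/pH 7 buffer, 0 °C) gives the C2,C7-dibenzoate C3 alcohol F11, and acetylation (Ac2O, pyridine, DMAP) gives 14.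

Further compounds
F1 | step 2 | racemic methyl 6-hydroxy-3,3-dimethoxycyclohexa-1,4-diene-1-carboxylate | COC(=O)C1=CC(OC)(OC)C=CC1O
F2 | step 2 | methyl (6R)-6-(acetyloxy)-3,3-dimethoxycyclohexa-1,4-diene-1-carboxylate | COC(=O)C1=CC(OC)(OC)C=C[C@H]1OC(C)=O
F3 | step 2 | methyl (6S)-6-hydroxy-3,3-dimethoxycyclohexa-1,4-diene-1-carboxylate | COC(=O)C1=CC(OC)(OC)C=C[C@@H]1O
F4 | step 6 | C3,C4-acetonide of enone 7 (C2 OTBDPS α, C3/C4 O-isopropylidene β, C5 ketone, methyl ester) | COC(=O)C1=CC(=O)[C@@H]2OC(C)(C)O[C@@H]2[C@H]1O[Si](c1ccccc1)(c1ccccc1)C(C)(C)C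
F5 | step 6 | C5 β-alcohol acetonide (C5 OH cis to the C4 oxygen) | COC(=O)C1=C[C@H](O)[C@@H]2OC(C)(C)O[C@@H]2[C@H]1O[Si](c1ccccc1)(c1ccccc1)C(C)(C)C
F6 | step 6 | C5 α 4-nitrobenzoate acetonide | COC(=O)C1=C[C@@H](OC(=O)c3ccc(cc3)[N+](=O)[O-])[C@@H]2OC(C)(C)O[C@@H]2[C@H]1O[Si](c1ccccc1)(c1ccccc1)C(C)(C)C
F7 | step 6 | C5 α-alcohol acetonide | COC(=O)C1=C[C@@H](O)[C@@H]2OC(C)(C)O[C@@H]2[C@H]1O[Si](c1ccccc1)(c1ccccc1)C(C)(C)C
F8 | step 11 | C3 4-methoxybenzyl ether (C1 CH2OBz, C2 OTBDPS, C4/C5 butane-2,3-diacetal) | O=C(OCC1=C[C@H]2O[C@](C)(OC)[C@@](C)(OC)O[C@@H]2[C@H](OCc3ccc(OC)cc3)[C@H]1O[Si](c1ccccc1)(c1ccccc1)C(C)(C)C)c1ccccc1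
F9 | step 11 | C2 alcohol C3 4-methoxybenzyl ether (C1 CH2OBz, C4/C5 butane-2,3-diacetal) | O=C(OCC1=C[C@H]2O[C@](C)(OC)[C@@](C)(OC)O[C@@H]2[C@H](OCc3ccc(OC)cc3)[C@H]1O)c1ccccc1
F10 | step 11 | C2,C7-dibenzoate C3 4-methoxybenzyl ether (C4/C5 butane-2,3-diacetal) | O=C(OCC1=C[C@H]2O[C@](C)(OC)[C@@](C)(OC)O[C@@H]2[C@H](OCc3ccc(OC)cc3)[C@H]1OC(=O)c1ccccc1)c1ccccc1
F11 | step 11 | C2,C7-dibenzoate C3 alcohol (C4/C5 butane-2,3-diacetal) | O=C(OCC1=C[C@H]2O[C@](C)(OC)[C@@](C)(OC)O[C@@H]2[C@H](O)[C@H]1OC(=O)c1ccccc1)c1ccccc1
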